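**Retrosynthetic overview** (flavan numbering: O1, C2, C3, C4, C4a, C5–C8, C8a)
- The side chain comes last: the target arises from an 8-allyl flavan by cross-metathesis with methacrolein, then one hydride step that reduces the enal and removes both pivaloyl groups.
- The flavan core (ring C, the C2 centre and the aromatic ring A) arises from an aryl aldehyde and a monocyclic 1-silyloxy diene by a hetero-Diels–Alder reaction that forms C2–C3 and O1–C8a, followed in the same pot by loss of silanol and isoaromatization.
- Enabling feature: in ring A, O1 on C8a and the methoxy oxygen on C7 flank C8 in a 1,3-relationship. Ring A is therefore the aromatized form of a 2-substituted cyclohexane-1,3-dione mono-enol ether, with C8a as carbonyl carbon and C4a as its α′-carbon. A vinyl group (C4=C3) on C4a makes C8a=C4a–C4=C3 a 1-oxy diene, and this 6-vinylcyclohexenone is an isomer of the 2-ethylphenol part of the flavan, so no redox step is needed.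
- The diene comes from cyclohexane-1,3-dione: C-allylation at the future C8, O-methylation (future C7), α′-vinylation at the future C4a (vinyl sulfoxide Michael addition, then pyrolysis), and O-silylation.
- Ring order: ring A is bought saturated and substituted first, ring B arrives with the aldehyde, ring C is closed in the key step, and ring A is aromatized in the same pot.

Key step: step 7

Assumption (remark on the chemistry): the sense of induction of the chromium catalyst with this diene class is not established. The ligand antipode written in step 7 stands for whichever antipode leads to attack on the Si face of the aldehyde, to be fixed in a model run.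

**Step 1**
Reactants: 1 cyclohexane-1,3-dione; 2 allyl acetate
Product: 3 2-(prop-2-en-1-yl)cyclohexane-1,3-dione
Conditions: Pd(PPh3)4 (cat.), Et3N, THF, 50 °C, dione in slight excess
Reagents that add atoms: allyl acetate, C=CCOC(C)=O
Why: Tsuji–Trost allylation, in which the soft dione enolate attacks the π-allylpalladium complex at carbon, so the future C8 substituent goes to the most acidic ring position without a regiochemical question.

**Step 2**
Reactants: 3 2-(prop-2-en-1-yl)cyclohexane-1,3-dione; 4 trimethyl orthoformate
Product: 5 3-methoxy-2-(prop-2-en-1-yl)cyclohex-2-en-1-one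
Conditions: HC(OMe)3, MeOH, TsOH (cat.), rt
Reagents that add atoms: trimethyl orthoformate, COC(OC)OC (methanol, CO, is the solvent and exchanges with it)
Why: acid-catalysed enol etherification of a symmetrical 2-substituted 1,3-dione can give only one vinylogous ester, which fixes the future C7 methoxy group and leaves one carbonyl group as the future C8a.

**Step 3**
Reactants: 5 3-methoxy-2-(prop-2-en-1-yl)cyclohex-2-en-1-one; 6 phenyl vinyl sulfoxide
Product: 8 3-methoxy-6-[2-(phenylsulfinyl)ethyl]-2-(prop-2-en-1-yl)cyclohex-2-en-1-one (mixture of diastereomers), via lithium enolate 7 (not isolated)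
Conditions: LiN(iPr)2, THF, −78 °C; then 6, −78 to −20 °C; aq NH4Cl
Reagents that add atoms: phenyl vinyl sulfoxide, C=CS(=O)c1ccccc1
Why: kinetic α′-deprotonation of the vinylogous ester (Stork–Danheiser regiochemistry) and Michael addition of the enolate to the vinyl sulfoxide as a vinyl cation equivalent; the stereocentres formed here are removed in steps 4 and 5.

**Step 4**
Reactants: 8 3-methoxy-6-[2-(phenylsulfinyl)ethyl]-2-(prop-2-en-1-yl)cyclohex-2-en-1-one
Product: 9 6-ethenyl-3-methoxy-2-(prop-2-en-1-yl)cyclohex-2-en-1-one (racemic)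
Conditions: toluene, 110 °C, CaCO3 (solid)
Reagents that add atoms: none
Why: sulfoxide pyrolysis (thermal syn-elimination) can only take a hydrogen from the carbon next to the ring, which gives the terminal vinyl group; the base-free medium is meant to keep the β,γ-double bond out of conjugation.

**Step 5**
Reactants: 9 6-ethenyl-3-methoxy-2-(prop-2-en-1-yl)cyclohex-2-en-1-one; 10 chlorotriethylsilane
Product: 12 triethyl{[1-ethenyl-4-methoxy-3-(prop-2-en-1-yl)cyclohexa-1,3-dien-2-yl]oxy}silane, via lithium dienolate 11 (not isolated)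
Conditions: LiN(iPr)2, THF, −78 °C; Et3SiCl, −78 to 0 °C; pentane, filtration, used crude
Reagents that add atoms: chlorotriethylsilane, CC[Si](Cl)(CC)CC
Why: silyl enol ether formation, in which the only α-hydrogen (on C6, also allylic) is removed and the dienolate is silylated on oxygen; this gives the 1-silyloxy-1,3-diene for step 7 and erases the C6 stereocentre.

**Step 6**
Reactants: 13 2,4-dihydroxybenzaldehyde; 14 pivaloyl chloride
Product: 15 4-formyl-1,3-phenylene bis(2,2-dimethylpropanoate)
Conditions: PivCl (2.5 equiv), Et3N, DMAP (cat.), CH2Cl2, 0 °C to rt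
Reagents that add atoms: pivaloyl chloride, CC(C)(C)C(=O)Cl
Why: DMAP-catalysed acylation of both phenols; the acyloxy groups make the aldehyde more electrophilic for step 7 and later retard ionization of the benzylic C2–O1 bond.

**Step 7**
Reactants: 12 triethyl{[1-ethenyl-4-methoxy-3-(prop-2-en-1-yl)cyclohexa-1,3-dien-2-yl]oxy}silane; 15 4-formyl-1,3-phenylene bis(2,2-dimethylpropanoate)
Product: 18 4-[(2S)-7-methoxy-8-(prop-2-en-1-yl)-3,4-dihydro-2H-chromen-2-yl]-1,3-phenylene bis(2,2-dimethylpropanoate), via silyl ketal cycloadduct 16 (not isolated), via isoaromatic triene 17 (not isolated)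
Conditions: [CrCl(L)] (5 mol%; L = Schiff base of 3-(1-adamantyl)-2-hydroxy-5-methylbenzaldehyde and (1S,2R)-1-aminoindan-2-ol), 4 Å MS, t-BuOMe, rt; then CH2Cl2, CF3CO2H (1 equiv), −20 to 0 °C
Reagents that add atoms: aldehyde 15, O=Cc1ccc(OC(=O)C(C)(C)C)cc1OC(=O)C(C)(C)C
Why: Proposed new method: the chromium-bound aldehyde should add across the semicyclic 1-silyloxy diene C8a(OSiEt3)=C4a–C4=C3 of 12 in an asynchronous concerted hetero-Diels–Alder reaction, in which the C2–C3 bond (free CH2 terminus to carbonyl carbon) leads and the O1–C8a bond closes the pyran ring onto the silyloxy-bearing terminus to give ketal 16; the closest known reaction types are the hetero-Diels–Alder reaction of 1-alkoxy and silyloxy dienes with aldehydes under tridentate Schiff-base chromium chloride catalysis and the acid-promoted isoaromatization of alkylidenecyclohexadienes. Ring C is closed by [4+2] cycloaddition (in the stepwise limit a 6-exo-trig collapse of the alkoxide onto the silyloxocarbenium carbon C8a), while ring A is not closed but aromatized: CF3CO2H ionizes the ketal with loss of Et3SiOH to a cation stabilized by O1 and the C7 methoxy group, loss of H6 gives triene 17, and protonation at C4 with loss of H5 gives the arene without any redox reagent. The only stereocentre, C2, is set by the chiral catalyst, which should shield the Re face of the bound aldehyde so that C3 adds to the Si face (S configuration); the configuration at the ketal carbon C8a of 16 is of no consequence. The step needs attack through C3 and not through C4a, and reaction through the s-cis diene: C4a is fully substituted, and only the s-cis conformer can give the ring-closed ketal that this catalyst class favours over open-chain Mukaiyama aldol products. The pivaloyl groups activate the aldehyde and disfavour heterolysis of the C2–O1 bond in the acid stage, which is run cold to outpace 6π ring opening of any 2H-pyran tautomer.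

**Step 8**
Reactants: 18 4-[(2S)-7-methoxy-8-(prop-2-en-1-yl)-3,4-dihydro-2H-chromen-2-yl]-1,3-phenylene bis(2,2-dimethylpropanoate); 19 methacrolein
Product: 20 4-[(2S)-7-methoxy-8-[(2E)-3-methyl-4-oxobut-2-en-1-yl]-3,4-dihydro-2H-chromen-2-yl]-1,3-phenylene bis(2,2-dimethylpropanoate)
Conditions: second-generation Grubbs catalyst (H2IMes)(PCy3)Cl2Ru=CHPh (5 mol%), methacrolein (excess), 1,4-benzoquinone (10 mol%), CH2Cl2, 40 °C
Reagents that add atoms: methacrolein, C=C(C)C=O
Why: olefin cross-metathesis of a terminal allyl arene with a 1,1-disubstituted electron-poor alkene should give the trisubstituted (E)-enal under thermodynamic control, with the formyl group trans to the larger substituent; benzoquinone suppresses ruthenium hydride migration of the allyl double bond.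

**Step 9**
Reactants: 20 4-[(2S)-7-methoxy-8-[(2E)-3-methyl-4-oxobut-2-en-1-yl]-3,4-dihydro-2H-chromen-2-yl]-1,3-phenylene bis(2,2-dimethylpropanoate)
Product: 21 morusyunnansin E = 4-[(2S)-8-[(2E)-4-hydroxy-3-methylbut-2-en-1-yl]-7-methoxy-3,4-dihydro-2H-chromen-2-yl]benzene-1,3-diol
Conditions: iBu2AlH (excess), CH2Cl2, −78 to 0 °C; aq KNaC4H4O6
Reagents that add atoms: none
Why: hydride reduction with iBu2AlH should reduce the enal in 1,2-fashion to the (E)-allylic alcohol and cleave both aryl pivalates in the same operation under non-basic conditions, so that neither the alkene geometry nor the C2 benzylic ether centre is touched.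

**Compound list**
1 | cyclohexane-1,3-dione | O=C1CCCC(=O)C1 | starting material
2 | allyl acetate | C=CCOC(C)=O | starting material
3 | 2-(prop-2-en-1-yl)cyclohexane-1,3-dione | C=CCC1C(=O)CCCC1=O | intermediate
4 | trimethyl orthoformate | COC(OC)OC | starting material
5 | 3-methoxy-2-(prop-2-en-1-yl)cyclohex-2-en-1-one | C=CCC1=C(OC)CCCC1=O | intermediate
6 | phenyl vinyl sulfoxide | C=CS(=O)c1ccccc1 | starting material
7 | lithium enolate of 5 (lithium 3-methoxy-2-(prop-2-en-1-yl)cyclohexa-1,5-dien-1-olate) | C=CCC1=C(OC)CCC=C1[O-].[Li+] | intermediate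
8 | 3-methoxy-6-[2-(phenylsulfinyl)ethyl]-2-(prop-2-en-1-yl)cyclohex-2-en-1-one, mixture of diastereomers | C=CCC1=C(OC)CCC(CCS(=O)c2ccccc2)C1=O | intermediate
9 | 6-ethenyl-3-methoxy-2-(prop-2-en-1-yl)cyclohex-2-en-1-one, racemic | C=CCC1=C(OC)CCC(C=C)C1=O | intermediate
10 | chlorotriethylsilane | CC[Si](Cl)(CC)CC | starting material
11 | lithium dienolate of 9 | C=CCC1=C(OC)CCC(C=C)=C1[O-].[Li+] | intermediate
12 | triethyl{[1-ethenyl-4-methoxy-3-(prop-2-en-1-yl)cyclohexa-1,3-dien-2-yl]oxy}silane | C=CCC1=C(OC)CCC(C=C)=C1O[Si](CC)(CC)CC | intermediate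
13 | 2,4-dihydroxybenzaldehyde | O=Cc1ccc(O)cc1O | starting material
14 | pivaloyl chloride | CC(C)(C)C(=O)Cl | starting material
15 | 4-formyl-1,3-phenylene bis(2,2-dimethylpropanoate) | O=Cc1ccc(OC(=O)C(C)(C)C)cc1OC(=O)C(C)(C)C | intermediate
16 | 4-[(2S)-7-methoxy-8-(prop-2-en-1-yl)-8a-(triethylsilyloxy)-3,5,6,8a-tetrahydro-2H-chromen-2-yl]-1,3-phenylene bis(2,2-dimethylpropanoate), ketal carbon C8a not controlled and not specified | COC1=C(CC=C)C2(O[Si](CC)(CC)CC)O[C@H](c3ccc(OC(=O)C(C)(C)C)cc3OC(=O)C(C)(C)C)CC=C2CC1 | intermediate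
17 | 4-[(2S)-7-methoxy-8-(prop-2-en-1-yl)-3,5-dihydro-2H-chromen-2-yl]-1,3-phenylene bis(2,2-dimethylpropanoate) | COC1=CCC2=CC[C@@H](c3ccc(OC(=O)C(C)(C)C)cc3OC(=O)C(C)(C)C)OC2=C1CC=C | intermediate
18 | 4-[(2S)-7-methoxy-8-(prop-2-en-1-yl)-3,4-dihydro-2H-chromen-2-yl]-1,3-phenylene bis(2,2-dimethylpropanoate) | COc1ccc2c(c1CC=C)O[C@H](c1ccc(OC(=O)C(C)(C)C)cc1OC(=O)C(C)(C)C)CC2 | intermediate
19 | methacrolein | C=C(C)C=O | starting material
20 | 4-[(2S)-7-methoxy-8-[(2E)-3-methyl-4-oxobut-2-en-1-yl]-3,4-dihydro-2H-chromen-2-yl]-1,3-phenylene bis(2,2-dimethylpropanoate) | COc1ccc2c(c1C/C=C(\C)C=O)O[C@H](c1ccc(OC(=O)C(C)(C)C)cc1OC(=O)C(C)(C)C)CC2 | intermediate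
21 | morusyunnansin E, 4-[(2S)-8-[(2E)-4-hydroxy-3-methylbut-2-en-1-yl]-7-methoxy-3,4-dihydro-2H-chromen-2-yl]benzene-1,3-diol | COc1ccc2c(c1C/C=C(\C)CO)O[C@H](c1ccc(O)cc1O)CC2 | target

**Step count**
Total steps: 9. Longest linear sequence: 8 (steps 1 to 5 and 7 to 9, from cyclohexane-1,3-dione); step 6 is a one-step side branch.

**Steps most likely to fail**

Step 7. Two processes threaten it. Addition through the s-trans conformer of the diene in an open, Mukaiyama-type manner would leave an (E)-alkylidene ketone that cannot close ring C. Reversible opening of the pyran ring before ring A has aromatized would erode the C2 configuration. The fallback uses known chemistry throughout and makes ring closure independent of alkene geometry by carrying C4 as a carbonyl group. It sets out from 5. C-Acetylation at C6 (LiN(iPr)2, THF, −78 °C; 1-acetylimidazole) should give 6-acetyl-3-methoxy-2-(prop-2-en-1-yl)cyclohex-2-en-1-one F1. Silylation on both oxygens (Me3SiOTf, Et3N, Et2O, 0 °C) should give the bis(trimethylsilyloxy) diene F2. Its vinylogous Mukaiyama aldol addition to 15 under Ti(OiPr)4 and the BINOL antipode that leads to Si-face attack, followed by CF3CO2H, should form C2–C3 and then O1–C8a by cyclocondensation to the dihydropyranone F3. DDQ in toluene should aromatize ring A to the flavanone F4. NaBH4 should give the flavan-4-ol F5. Ionic hydrogenation with Et3SiH and CF3CO2H should remove the benzylic hydroxyl group and come back to the route at 18.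

Step 4. The sulfenic acid set free may move the new double bond into conjugation with the ketone, or add back to it. The fallback changes the order of events so that no enolizable ketone is present during the pyrolysis. It sets out from 8. LiN(iPr)2 and Et3SiCl (THF, −78 °C) should give the silyl dienol ether sulfoxide F6. Its pyrolysis (toluene, 90 °C, CaCO3), eased because the hydrogen removed is allylic, should come back to the route at 12.

Step 8. Metathesis at the doubly ortho-flanked allyl group may be slow, the allyl double bond may migrate into conjugation with ring A, and control of the alkene geometry may be incomplete. The fallback builds the trisubstituted alkene by olefination. It sets out from 18. Lemieux–Johnson cleavage (OsO4 cat., NaIO4, 2,6-lutidine, dioxane–water) should give the arylacetaldehyde F7. Wittig olefination with the stabilized ylide ethyl 2-(triphenylphosphoranylidene)propanoate (toluene, rt) should give the (E)-ester F8. iBu2AlH (excess, CH2Cl2, −78 to 0 °C) should reduce the ester, remove both pivaloyl groups and come back to the route at 21.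

**Further compounds**
F1 | step 7 | 6-acetyl-3-methoxy-2-(prop-2-en-1-yl)cyclohex-2-en-1-one | C=CCC1=C(OC)CCC(C(C)=O)C1=O
F2 | step 7 | {[4-methoxy-3-(prop-2-en-1-yl)-1-[1-(trimethylsilyloxy)ethenyl]cyclohexa-1,3-dien-2-yl]oxy}trimethylsilane | C=CCC1=C(OC)CCC(C(=C)O[Si](C)(C)C)=C1O[Si](C)(C)C
F3 | step 7 | 4-[(2S)-7-methoxy-4-oxo-8-(prop-2-en-1-yl)-2,3,5,6-tetrahydro-4H-chromen-2-yl]-1,3-phenylene bis(2,2-dimethylpropanoate) | COC1=C(CC=C)C2=C(CC1)C(=O)C[C@@H](c3ccc(OC(=O)C(C)(C)C)cc3OC(=O)C(C)(C)C)O2
F4 | step 7 | 4-[(2S)-7-methoxy-4-oxo-8-(prop-2-en-1-yl)-3,4-dihydro-2H-chromen-2-yl]-1,3-phenylene bis(2,2-dimethylpropanoate) | COc1ccc2c(c1CC=C)O[C@H](c1ccc(OC(=O)C(C)(C)C)cc1OC(=O)C(C)(C)C)CC2=O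
F5 | step 7 | 4-[(2S)-4-hydroxy-7-methoxy-8-(prop-2-en-1-yl)-3,4-dihydro-2H-chromen-2-yl]-1,3-phenylene bis(2,2-dimethylpropanoate), C4 epimers | COc1ccc2c(c1CC=C)O[C@H](c1ccc(OC(=O)C(C)(C)C)cc1OC(=O)C(C)(C)C)CC2O
F6 | step 4 | triethyl{[4-methoxy-1-[2-(phenylsulfinyl)ethyl]-3-(prop-2-en-1-yl)cyclohexa-1,3-dien-2-yl]oxy}silane | C=CCC1=C(OC)CCC(CCS(=O)c2ccccc2)=C1O[Si](CC)(CC)CC
F7 | step 8 | 4-[(2S)-7-methoxy-8-(2-oxoethyl)-3,4-dihydro-2H-chromen-2-yl]-1,3-phenylene bis(2,2-dimethylpropanoate) | COc1ccc2c(c1CC=O)O[C@H](c1ccc(OC(=O)C(C)(C)C)cc1OC(=O)C(C)(C)C)CC2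
F8 | step 8 | 4-[(2S)-8-[(2E)-4-ethoxy-3-methyl-4-oxobut-2-en-1-yl]-7-methoxy-3,4-dihydro-2H-chromen-2-yl]-1,3-phenylene bis(2,2-dimethylpropanoate) | COc1ccc2c(c1C/C=C(\C)C(=O)OCC)O[C@H](c1ccc(OC(=O)C(C)(C)C)cc1OC(=O)C(C)(C)C)CC2
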